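**Retrosynthetic overview**

1. The 7-O–CH2 ether bond of the side chain is cut last: a 4′-O-silylated (2R,3R)-aromadendrin and (E)-4-chloro-2-methylbut-2-en-1-ol (from 2-methyl-2-vinyloxirane).
2. The α-ketol of ring C goes back to a 2-aryl-2H-chromene: the C4 ketone from the benzylic carbinol of a 3,4-cis-diol, the diol from the C3=C4 alkene, with the C3–OH set anti to the 2-aryl group.
3. Key disconnection: O1–C2 and C3–C4 are cut together, with a formyl group on C3 as removable activator. This gives 4,6-bis(benzyloxy)-2-hydroxybenzaldehyde (ring A with O1 and C4) and (E)-4-(triisopropylsilyloxy)cinnamaldehyde (ring B with C2 and C3). Forward, an enantioselective amine-catalysed domino oxa-Michael/aldol condensation sets C2.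
4. Enabling feature: on ring A the phenolic oxygen O1 (on C8a) and the carbonyl carbon C4 (on C4a) are ortho to each other. This nucleophile/electrophile pair spans exactly the two-carbon unit C2–C3, and C2 is benzylic to ring B, so it is the β-carbon of a cinnamaldehyde.
5. Ring order: rings A and B come from commercial aldehydes; ring C is the only ring formed (step 4).

Key step: step 4

Remark on the chemistry: the sense of induction in step 4 is taken from the usual shielding model of diarylprolinol silyl ether iminium ions, which for the (S)-catalyst leads to the 2R series. Compound 13 is used as the racemate because its stereocenter is lost in step 9.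

**Step 1**
Reactants: 1 2,4,6-trihydroxybenzaldehyde
Product: 2 4,6-bis(benzyloxy)-2-hydroxybenzaldehyde
Conditions: BnBr (2.05 equiv), K2CO3 (2.2 equiv), DMF, 0 °C to rt
Reagents that add atoms: benzyl bromide, BrCc1ccccc1
Why: Williamson etherification: the 4-OH and one of the two equivalent ortho-OH groups are benzylated, and with two equivalents of benzyl bromide the last ortho-OH should stay free because it is hydrogen-bonded to the formyl group and is the least nucleophilic.

**Step 2**
Reactants: 3 4-hydroxybenzaldehyde
Product: 4 4-(triisopropylsilyloxy)benzaldehyde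
Conditions: TIPSCl (1.1 equiv), imidazole (2 equiv), DMF, rt
Reagents that add atoms: triisopropylsilyl chloride, CC(C)[Si](Cl)(C(C)C)C(C)C
Why: Silylation of the phenol with a bulky silyl chloride and imidazole; the triisopropylsilyl ether is chosen because it should survive every later step up to the buffered fluoride treatment at the end.

**Step 3**
Reactants: 4 4-(triisopropylsilyloxy)benzaldehyde
Product: 5 (E)-3-[4-(triisopropylsilyloxy)phenyl]prop-2-enal
Conditions: Ph3P=CHCHO (1.2 equiv), toluene, 80 °C
Reagents that add atoms: (triphenylphosphoranylidene)acetaldehyde, O=CC=P(c1ccccc1)(c1ccccc1)c1ccccc1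
Why: Wittig olefination with a stabilised formyl-substituted ylide, which should give the E-enal and adds the two carbons that become C3 and the temporary formyl group (the aldehyde carbon of 4 becomes C2).

**Step 4**
Reactants: 2 4,6-bis(benzyloxy)-2-hydroxybenzaldehyde; 5 (E)-3-[4-(triisopropylsilyloxy)phenyl]prop-2-enal
Product: 8 (R)-5,7-bis(benzyloxy)-2-[4-(triisopropylsilyloxy)phenyl]-2H-chromene-3-carbaldehyde, via iminium ion 6 (not isolated), via enamine 7 (not isolated)
Conditions: 2 (1.0 equiv), 5 (1.3 equiv), (S)-α,α-diphenylprolinol trimethylsilyl ether (20 mol %), 2-nitrobenzoic acid (20 mol %), 4 Å molecular sieves, toluene, rt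
Reagents that add atoms: none
Why: Domino oxa-Michael/aldol condensation under iminium–enamine catalysis: the amine and enal 5 give the E-iminium ion 6, the phenolic O1 of 2 adds to its β-carbon (C2) to give enamine 7, whose nucleophilic carbon (C3) attacks the ortho-formyl carbon (C4), and loss of water and hydrolysis then release 8 and the amine. The closest known reaction type is the diarylprolinol silyl ether-catalysed condensation of salicylaldehydes with cinnamaldehydes to 2-aryl-2H-chromene-3-carbaldehydes. Ring C closes at C3–C4 by a 6-exo-trig (enolexo) aldol addition, the O1–C2 bond having been made first between the two components. C2, the only stereocenter formed, is set by the catalyst: the diphenyl(trimethylsilyloxy)methyl group shields one face of 6, so O1 should add to the open face and give the 2R configuration. The step needs O-attack of the phenol instead of C-attack of the electron-rich ring A and it needs capture of the reversible oxa-Michael adduct; the formyl group of 2 deactivates the ring carbons and sits ortho to O1 within reach of the enamine, and the dehydration that follows makes the sequence irreversible.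

**Step 5**
Reactants: 8 (R)-5,7-bis(benzyloxy)-2-[4-(triisopropylsilyloxy)phenyl]-2H-chromene-3-carbaldehyde
Product: 9 (S)-5,7-bis(benzyloxy)-2-[4-(triisopropylsilyloxy)phenyl]-2H-chromene
Conditions: RhCl(PPh3)3 (1.1 equiv), toluene, 80 °C, argon
Reagents that add atoms: none
Why: Tsuji–Wilkinson decarbonylation of an α,β-unsaturated aldehyde (oxidative addition of the formyl C–H bond, extrusion of carbon monoxide, C–H reductive elimination) should remove the activating formyl group and leave the C3=C4 double bond in place; C2 is not involved, and the temperature is held at 80 °C to keep the 2H-chromene from racemizing by thermal ring opening.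

**Step 6**
Reactants: 9 (S)-5,7-bis(benzyloxy)-2-[4-(triisopropylsilyloxy)phenyl]-2H-chromene
Product: 10 (2R,3S,4S)-5,7-bis(benzyloxy)-2-[4-(triisopropylsilyloxy)phenyl]chromane-3,4-diol
Conditions: OsO4 (5 mol %), N-methylmorpholine N-oxide (1.5 equiv), acetone/H2O (10:1), 0 °C to rt
Reagents that add atoms: osmium tetroxide, O=[Os](=O)(=O)=O; N-methylmorpholine N-oxide, C[N+]1([O-])CCOCC1; water, O
Why: Upjohn dihydroxylation: OsO4 should add to the electron-rich C3=C4 bond from the face opposite to the 2-aryl group (substrate control), so the C3–OH is set trans to the aryl group as the target requires, and the C4–OH, set cis to it, is oxidised away in step 7.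

**Step 7**
Reactants: 10 (2R,3S,4S)-5,7-bis(benzyloxy)-2-[4-(triisopropylsilyloxy)phenyl]chromane-3,4-diol
Product: 11 (2R,3R)-5,7-bis(benzyloxy)-3-hydroxy-2-[4-(triisopropylsilyloxy)phenyl]chroman-4-one
Conditions: DDQ (1.1 equiv), 1,4-dioxane, rt
Reagents that add atoms: none
Why: DDQ oxidation of a benzylic alcohol by hydride abstraction: only the C4 carbinol, activated by the 5,7-dioxygenated ring A, should be oxidised to the aryl ketone, while the non-benzylic C3 carbinol and the stereocenters C2 and C3 stay as they are.

**Step 8**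
Reactants: 11 (2R,3R)-5,7-bis(benzyloxy)-3-hydroxy-2-[4-(triisopropylsilyloxy)phenyl]chroman-4-one
Product: 12 (2R,3R)-3,5,7-trihydroxy-2-[4-(triisopropylsilyloxy)phenyl]chroman-4-one
Conditions: H2 (1 atm), Pd/C (10 wt %), EtOAc/MeOH, rt
Reagents that add atoms: none
Why: Hydrogenolysis of the two benzyl aryl ethers over palladium frees the 5- and 7-OH groups, while the aryl silyl ether, the ketone and both stereocenters should be left untouched under these neutral conditions.

**Step 9**
Reactants: 13 2-methyl-2-vinyloxirane (racemic)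
Product: 14 (E)-4-chloro-2-methylbut-2-en-1-ol
Conditions: TiCl4 (1.0 equiv), CH2Cl2, −80 °C; aqueous work-up
Reagents that add atoms: titanium tetrachloride, Cl[Ti](Cl)(Cl)Cl
Why: Lewis acid-promoted SN2′ opening of a vinyl epoxide: TiCl4 activates the epoxide oxygen and chloride adds to the vinyl terminus, which should give the E-configured 1,4-chlorohydrin (CH2OH and CH2Cl trans); the stereocenter of 13 is lost and none is formed.

**Step 10**
Reactants: 12 (2R,3R)-3,5,7-trihydroxy-2-[4-(triisopropylsilyloxy)phenyl]chroman-4-one; 14 (E)-4-chloro-2-methylbut-2-en-1-ol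
Product: 15 (2R,3R)-3,5-dihydroxy-7-{[(E)-4-hydroxy-3-methylbut-2-en-1-yl]oxy}-2-[4-(triisopropylsilyloxy)phenyl]chroman-4-one
Conditions: 14 (1.2 equiv), K2CO3 (1.1 equiv), acetone, 45 °C, argon
Reagents that add atoms: none
Why: Williamson etherification: the 7-OH, para to the C4 carbonyl, is the most acidic hydroxyl of 12 and should be the one deprotonated by one equivalent of carbonate (the 5-OH is hydrogen-bonded to the carbonyl, the 3-OH is an alcohol, the 4′-oxygen is silylated), and SN2 displacement of the primary allylic chloride keeps the E geometry and leaves C2 and C3 alone.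

**Step 11**
Reactants: 15 (2R,3R)-3,5-dihydroxy-7-{[(E)-4-hydroxy-3-methylbut-2-en-1-yl]oxy}-2-[4-(triisopropylsilyloxy)phenyl]chroman-4-one
Product: 16 (2R,3R)-3,5-dihydroxy-7-{[(E)-4-hydroxy-3-methylbut-2-en-1-yl]oxy}-2-(4-hydroxyphenyl)chroman-4-one
Conditions: Bu4NF (1.1 equiv), AcOH (1.1 equiv), THF, 0 °C
Reagents that add atoms: none
Why: Fluoride-mediated cleavage of the aryl triisopropylsilyl ether; buffering with acetic acid keeps the medium from becoming basic, so the base-sensitive trans-dihydroflavonol should neither epimerise nor open, and the allylic ether and alcohol are inert.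

**Compound list**

1 | 2,4,6-trihydroxybenzaldehyde | O=Cc1c(O)cc(O)cc1O | starting material
2 | 4,6-bis(benzyloxy)-2-hydroxybenzaldehyde | O=Cc1c(O)cc(OCc2ccccc2)cc1OCc1ccccc1 | intermediate
3 | 4-hydroxybenzaldehyde | O=Cc1ccc(O)cc1 | starting material
4 | 4-(triisopropylsilyloxy)benzaldehyde | O=Cc1ccc(O[Si](C(C)C)(C(C)C)C(C)C)cc1 | intermediate
5 | (E)-3-[4-(triisopropylsilyloxy)phenyl]prop-2-enal | O=C/C=C/c1ccc(O[Si](C(C)C)(C(C)C)C(C)C)cc1 | intermediate
6 | iminium ion from 5 and (S)-α,α-diphenylprolinol trimethylsilyl ether (2-nitrobenzoate salt) | C[Si](C)(C)OC(c1ccccc1)(c1ccccc1)[C@@H]1CCC[N+]1=C/C=C/c1ccc(O[Si](C(C)C)(C(C)C)C(C)C)cc1.[O-]C(=O)c1ccccc1[N+](=O)[O-] | intermediate (not isolated)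
7 | catalyst-bound enamine from oxa-Michael addition of 2 to 6 (new C–O stereocenter as in 8) | C[Si](C)(C)OC(c1ccccc1)(c1ccccc1)[C@@H]1CCCN1/C=C/[C@@H](c1ccc(O[Si](C(C)C)(C(C)C)C(C)C)cc1)Oc1cc(OCc2ccccc2)cc(OCc2ccccc2)c1C=O | intermediate (not isolated)
8 | (R)-5,7-bis(benzyloxy)-2-[4-(triisopropylsilyloxy)phenyl]-2H-chromene-3-carbaldehyde | c1ccccc1COc1cc(OCc3ccccc3)c2c(c1)O[C@H](c1ccc(O[Si](C(C)C)(C(C)C)C(C)C)cc1)C(C=O)=C2 | intermediate
9 | (S)-5,7-bis(benzyloxy)-2-[4-(triisopropylsilyloxy)phenyl]-2H-chromene (same spatial arrangement at C2 as in 8; only the descriptor changes) | c1ccccc1COc1cc(OCc3ccccc3)c2c(c1)O[C@H](c1ccc(O[Si](C(C)C)(C(C)C)C(C)C)cc1)C=C2 | intermediate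
10 | (2R,3S,4S)-5,7-bis(benzyloxy)-2-[4-(triisopropylsilyloxy)phenyl]chromane-3,4-diol (2,3-trans, 3,4-cis) | c1ccccc1COc1cc(OCc3ccccc3)c2c(c1)O[C@H](c1ccc(O[Si](C(C)C)(C(C)C)C(C)C)cc1)[C@@H](O)[C@H]2O | intermediate
11 | (2R,3R)-5,7-bis(benzyloxy)-3-hydroxy-2-[4-(triisopropylsilyloxy)phenyl]chroman-4-one | c1ccccc1COc1cc(OCc3ccccc3)c2c(c1)O[C@H](c1ccc(O[Si](C(C)C)(C(C)C)C(C)C)cc1)[C@@H](O)C2=O | intermediate
12 | (2R,3R)-3,5,7-trihydroxy-2-[4-(triisopropylsilyloxy)phenyl]chroman-4-one | Oc1cc(O)c2c(c1)O[C@H](c1ccc(O[Si](C(C)C)(C(C)C)C(C)C)cc1)[C@@H](O)C2=O | intermediate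
13 | 2-methyl-2-vinyloxirane (racemic) | CC1(C=C)CO1 | starting material
14 | (E)-4-chloro-2-methylbut-2-en-1-ol | C/C(=C\CCl)CO | intermediate
15 | (2R,3R)-3,5-dihydroxy-7-{[(E)-4-hydroxy-3-methylbut-2-en-1-yl]oxy}-2-[4-(triisopropylsilyloxy)phenyl]chroman-4-one | C/C(=C\COc1cc(O)c2c(c1)O[C@H](c1ccc(O[Si](C(C)C)(C(C)C)C(C)C)cc1)[C@@H](O)C2=O)CO | intermediate
16 | (2R,3R)-3,5-dihydroxy-7-{[(E)-4-hydroxy-3-methylbut-2-en-1-yl]oxy}-2-(4-hydroxyphenyl)chroman-4-one | C/C(=C\COc1cc(O)c2c(c1)O[C@H](c1ccc(O)cc1)[C@@H](O)C2=O)CO | target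

**Step count and risks**

Total step count: 11. Longest linear sequence: 9 steps (steps 2, 3, 4, 5, 6, 7, 8, 10 and 11, from 3 to 16).

The three steps most likely to fail:

Step 5 (decarbonylation). What may go wrong: carbon monoxide extrusion from the hindered enal may be slow, and at the temperature it needs the 2H-chromene may lose its configuration at C2 by reversible thermal opening and reclosure of the O1–C2 bond. The fallback sets out from 8, removes the double bond before the formyl group and needs no heating. Upjohn dihydroxylation of the enal double bond of 8 (OsO4, N-methylmorpholine N-oxide), anti to the 2-aryl group, should give (2R)-5,7-bis(benzyloxy)-3,4-dihydroxy-2-[4-(triisopropylsilyloxy)phenyl]chromane-3-carbaldehyde F1. DDQ oxidation of its benzylic C4 carbinol should give (2R)-5,7-bis(benzyloxy)-3-hydroxy-4-oxo-2-[4-(triisopropylsilyloxy)phenyl]chromane-3-carbaldehyde F2. Retro-Claisen deformylation of this non-enolisable β-keto aldehyde with aqueous NaHCO3 in THF at rt, with protonation at C3 settling to the more stable trans isomer, comes back to the route at 11.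

Step 4 (key step). What may go wrong: with the hindered, electron-rich aldehyde 2 the aldol closure may be slow, so that the oxa-Michael addition reverts and the enantioselectivity erodes, or ring A may attack the iminium ion through carbon. The fallback sets out from 2 and 5 and makes the same two bonds in separate, known operations. Luche reduction of 5 (NaBH4, CeCl3, MeOH) gives (E)-3-[4-(triisopropylsilyloxy)phenyl]prop-2-en-1-ol F3, and methyl chloroformate with pyridine gives methyl (E)-3-[4-(triisopropylsilyloxy)phenyl]prop-2-en-1-yl carbonate F4. Enantioselective allylic etherification of F4 with the phenoxide of 2 ([Ir(cod)Cl]2, chiral phosphoramidite ligand, K3PO4, THF) forms the O1–C2 bond at the benzylic terminus. With the proper ligand enantiomer it should give 4,6-bis(benzyloxy)-2-({(1S)-1-[4-(triisopropylsilyloxy)phenyl]prop-2-en-1-yl}oxy)benzaldehyde F5. Wittig methylenation of the formyl group (Ph3P=CH2) gives 1,5-bis(benzyloxy)-2-ethenyl-3-({(1S)-1-[4-(triisopropylsilyloxy)phenyl]prop-2-en-1-yl}oxy)benzene F6. Ring-closing metathesis with the second-generation Grubbs catalyst forms the C3=C4 bond and comes back to the route at 9, so that 8 and step 5 are bypassed.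

Step 10 (side-chain etherification). What may go wrong: under carbonate the dihydroflavonol may epimerise or open, and the aryl silyl ether may be partly lost, which would lead to alkylation at the 4′-oxygen as well. The fallback sets out from 12 and uses neutral conditions. Tsuji–Trost-type opening of 2-methyl-2-vinyloxirane 13 with Pd(PPh3)4 (5 mol %) in THF at rt, the acidic 7-OH of 12 acting as pronucleophile and adding at the distal carbon of the allyl unit, should give the E-configured 1,4-adduct and so comes back to the route at 15. This fallback makes no new compound (F0).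

**Further compounds**

F1 | step 5 | (2R)-5,7-bis(benzyloxy)-3,4-dihydroxy-2-[4-(triisopropylsilyloxy)phenyl]chromane-3-carbaldehyde (both hydroxyls trans to the aryl group) | c1ccccc1COc1cc(OCc3ccccc3)c2c(c1)O[C@H](c1ccc(O[Si](C(C)C)(C(C)C)C(C)C)cc1)[C@](O)(C=O)[C@H]2O
F2 | step 5 | (2R)-5,7-bis(benzyloxy)-3-hydroxy-4-oxo-2-[4-(triisopropylsilyloxy)phenyl]chromane-3-carbaldehyde (3-hydroxyl trans to the aryl group) | c1ccccc1COc1cc(OCc3ccccc3)c2c(c1)O[C@H](c1ccc(O[Si](C(C)C)(C(C)C)C(C)C)cc1)[C@](O)(C=O)C2=O
F3 | step 4 | (E)-3-[4-(triisopropylsilyloxy)phenyl]prop-2-en-1-ol | OC/C=C/c1ccc(O[Si](C(C)C)(C(C)C)C(C)C)cc1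
F4 | step 4 | methyl (E)-3-[4-(triisopropylsilyloxy)phenyl]prop-2-en-1-yl carbonate | COC(=O)OC/C=C/c1ccc(O[Si](C(C)C)(C(C)C)C(C)C)cc1
F5 | step 4 | 4,6-bis(benzyloxy)-2-({(1S)-1-[4-(triisopropylsilyloxy)phenyl]prop-2-en-1-yl}oxy)benzaldehyde | O=Cc1c(OCc2ccccc2)cc(OCc2ccccc2)cc1O[C@H](c1ccc(O[Si](C(C)C)(C(C)C)C(C)C)cc1)C=C
F6 | step 4 | 1,5-bis(benzyloxy)-2-ethenyl-3-({(1S)-1-[4-(triisopropylsilyloxy)phenyl]prop-2-en-1-yl}oxy)benzene | C=Cc1c(OCc2ccccc2)cc(OCc2ccccc2)cc1O[C@H](c1ccc(O[Si](C(C)C)(C(C)C)C(C)C)cc1)C=C
F0 | step 10 | none | none
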